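4 questions stand here, and one counted quantity serves them.

in all of them: substrate 2.8 M; gas 200 mM (held)

| flask | catalyst | temperature | remark | time |
|---|---|---|---|---|
| ochre | 2.8 mM | 32 °C | run made earlier |  |
| amber | 6.3 mM | 49 °C | run made earlier |  |
| spring | 4.2 mM | 55 °C |  | 3.0 min |
| autumn | 4.2 mM | 25 °C |  | 3.0 min |
| dawn | 4.2 mM | 40 °C |  | 3.0 min |

| run | time / min | target / % | uncatalysed product / % |
|---|---|---|---|
| ochre | 0.833 | 2.9 | 9.7 |
| ochre | 2.50 | 7.8 | 29.8 |
| ochre | 4.00 | 11.9 | 44.3 |
| ochre | 6.00 | 16.5 | 58.9 |
| ochre | 10.0 | 20.5 | 72.8 |
| amber | 0.667 | 5.5 | 11.5 |
| amber | 1.33 | 11.8 | 22.9 |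
| amber | 2.00 | 17.2 | 33.5 |
| amber | 2.50 | 20.5 | 40.4 |
| amber | 3.00 | 23.2 | 47.1 |

(each reading ± 0.3 percentage points)

- the numbers in the tables scatter with a standard deviation of 0.3 percentage points
- at the start none of the gas is in solution

* the best flask by share of target in all that became target or uncatalysed product; "all alike" if 1.5 percentage points covers them all (spring / autumn / dawn / all alike)
* share of target in all that became target or uncatalysed product, spring
* share of target in all that became target or uncatalysed product, autumn
* share of target in all that became target or uncatalysed product, dawn

Substrate leaves by two routes: with catalyst to target, and without it to uncatalysed product. The gas is held alike in every flask. Draw target against uncatalysed product, each as a fraction of the substrate charged, and start at the origin. In the ochre run the slope to the first point is 0.299, and to the last 0.282. In the amber run these are 0.478 and 0.493. Within the scatter you see no knee, even with 6.70% of the substrate left in ochre. If the line stays straight to the end, it stops where its two fractions sum to one, so the target level is: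

share = slope ÷ (slope + 1), which reads 22.0% for ochre

Now count turnovers, dividing each slope by the catalyst as a fraction of the substrate charge:

ochre: 282
amber: 219

Catalyst and temperature changed together, so I assume first order in catalyst and a constant factor per degree. The number to carry is the turnover count, a selectivity factor: the turnovers one catalyst makes for each whole charge's worth of uncatalysed product, reckoned from the slope of the line. For the new flasks, whose catalyst fraction is 0.150%:

autumn: 312, share 31.9%
dawn: 250, share 27.3%
spring: 200, share 23.1%

So in my reckoning autumn leads spring by 8.8 percentage points, more than the margin.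

The forecast gives autumn, with 31% there (24% to 36%), 27.3% for dawn and 24% for spring, which differs from mine at autumn and spring, and it warns: “A lower order would reverse the trend”.

The flasks give autumn, with 31.2% there, 27.2% for dawn and 23.9% for spring.

substrate + partner → uncatalysed product (k = 0.890 M⁻¹ min⁻¹, Ea = 52.0 kJ mol⁻¹); substrate + partner + catalyst → catalyst + target (k = 96.0 M⁻² min⁻¹, Ea = 42.0 kJ mol⁻¹); gas ⇌ partner, rate k3*(csat - [partner]) (kL = 5.10 min⁻¹); (constants at 25 °C) Autumn still holds 62% of its substrate at 3.00 min, yet its share at 30.0 min is 31.2%. A neighbour of autumn is charged with 0.0071 M of catalyst, and the carried count gives it a slope of 0.792 and a share of 44.2%. That neighbour flask gives a share of 43.4%.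

Readings and results were computed with constants of no real substance; scatter was added.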